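The plan rests on dissecting the benzene ring of the dihydrobenzofuran (C3a, C4, C5, C6, C7, C7a) into three alkynes. The oxygen on C4 becomes a silyloxyalkyne, the ring oxygen on C7a an ynol ether, the styryl group on C6 comes from a terminal enyne, and the O1–C2–C3 chain that links C7a to C3a ties the first two alkynes into a 1,6-diyne. A single ruthenium-catalysed (2+2+2) cycloaddition then forms C3a–C7a, C4–C5 and C6–C7 and closes the arene and the dihydrofuran ring together. Its precursor is an enantiopure anti diyne that already holds both stereocentres, made from an auxiliary-controlled anti-aldol adduct.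

Key step: step 7

Remarks on the chemistry
- Atom numbers C2 to C7a are those of the 2,3-dihydro-1-benzofuran core of the target, whose SMILES reads as (2S,3S), trans.
- Assumed sense of induction in step 2: the magnesium-chelated Z-enolate of the (S)-configured auxiliary is attacked on the face away from its benzyl group, which corresponds to the (2R,3S) anti adduct.
- Order of operations: the ester is homologated while the neighbouring oxygen is a bare alkoxide, and the ynol ether is installed last. A β-alkenyloxy or β-alkynyloxy ester would be open to β-elimination, and a dichlorovinyl ether would not survive the butyllithium that the homologation needs.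
- The diyne is a heat- and acid-sensitive benzylic ynol ether; it should be filtered through basic alumina, kept cold and used at once.
- The starting materials of steps 1, 2, 5 and 6 and Cp*RuCl(cod) are taken as commercial.

Step 1
Reactants: 1 [3,5-bis(benzyloxy)phenyl]acetic acid; 2 (4S)-4-benzyl-1,3-oxazolidin-2-one
Product: 4 (4S)-4-benzyl-3-{[3,5-bis(benzyloxy)phenyl]acetyl}-1,3-oxazolidin-2-one, via mixed pivalic anhydride 3 (not isolated)
Conditions: t-BuCOCl, Et3N, THF, −20 °C; then LiCl, 2, −20 °C → rt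
Reagents that add atoms: none
Why: N-acylation of an Evans oxazolidinone through the mixed pivalic anhydride with LiCl/Et3N is routine for arylacetic acids and creates no stereocentre.

Step 2
Reactants: 4 (4S)-4-benzyl-3-{[3,5-bis(benzyloxy)phenyl]acetyl}-1,3-oxazolidin-2-one; 5 3,4-bis(benzyloxy)benzaldehyde
Product: 7 (4S)-4-benzyl-3-{(2R,3S)-3-[3,4-bis(benzyloxy)phenyl]-2-[3,5-bis(benzyloxy)phenyl]-3-hydroxypropanoyl}-1,3-oxazolidin-2-one, via trimethylsilyl ether 6 (not isolated)
Conditions: MgCl2 (0.2 equiv), NaSbF6 (0.3 equiv), Et3N, Me3SiCl, EtOAc, rt; then 1 M HCl, THF, 0 °C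
Reagents that add atoms: none
Why: In this Evans magnesium-halide-catalysed direct anti-aldol reaction, soft enolisation gives the chelated Z-enolate, which should add to the non-enolisable aldehyde through a boat-like transition state on the face away from the benzyl group of the auxiliary, so that C2 becomes R and C3 becomes S (anti), while silylation of the aldolate by Me3SiCl makes the addition irreversible.

Step 3
Reactants: 7 (4S)-4-benzyl-3-{(2R,3S)-3-[3,4-bis(benzyloxy)phenyl]-2-[3,5-bis(benzyloxy)phenyl]-3-hydroxypropanoyl}-1,3-oxazolidin-2-one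
Product: 10 methyl (2R,3S)-3-[3,4-bis(benzyloxy)phenyl]-2-[3,5-bis(benzyloxy)phenyl]-3-hydroxypropanoate, via peroxy acid 8 (not isolated), via carboxylic acid 9 (not isolated)
Conditions: LiOH, H2O2, THF–H2O, 0 °C; Na2SO3; aq. HCl to pH 3, extraction; crude acid, Me3SiCHN2, PhMe–MeOH, 0 °C
Reagents that add atoms: hydrogen peroxide, OO; (trimethylsilyl)diazomethane, C[Si](C)(C)C=[N+]=[N-]
Why: Hydroperoxide cleaves the exocyclic imide carbonyl under conditions too weakly basic for retro-aldol cleavage or epimerisation of the α-aryl centre, and Me3SiCHN2 then esterifies the acid under neutral conditions (standard auxiliary removal and diazoalkane esterification, no stereocentre touched).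

Step 4
Reactants: 10 methyl (2R,3S)-3-[3,4-bis(benzyloxy)phenyl]-2-[3,5-bis(benzyloxy)phenyl]-3-hydroxypropanoate
Product: 13 (1S,2S)-1-[3,4-bis(benzyloxy)phenyl]-2-[3,5-bis(benzyloxy)phenyl]-4-[(triisopropylsilyl)oxy]but-3-yn-1-ol, via dilithium dibromoenolate 11 (not isolated), via dilithium ynolate 12 (not isolated)
Conditions: 10, LiN(SiMe3)2 (1 equiv), THF, −78 °C; added to CH2Br2/lithium 2,2,6,6-tetramethylpiperidide, −78 °C; LiN(SiMe3)2, −78 → −20 °C; n-BuLi, −78 → 0 °C; i-Pr3SiCl, −78 → 0 °C; H2O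
Reagents that add atoms: dibromomethane, BrCBr; chlorotriisopropylsilane, CC(C)[Si](Cl)(C(C)C)C(C)C
Why: This is the Kowalski ester homologation stopped at the ynolate, which is silylated on oxygen (the standard entry to silyloxyalkynes): the lithium alkoxide formed first cannot be expelled and disfavours enolisation, the benzylic carbon migrates to the carbenoid carbon with retention so that C2 keeps its configuration, and the hindered secondary lithium alkoxide should not compete with the ynolate for i-Pr3SiCl at low temperature.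

Step 5
Reactants: 13 (1S,2S)-1-[3,4-bis(benzyloxy)phenyl]-2-[3,5-bis(benzyloxy)phenyl]-4-[(triisopropylsilyl)oxy]but-3-yn-1-ol; 14 trichloroethylene
Product: 17 (1S,2S)-1-[3,4-bis(benzyloxy)phenyl]-2-[3,5-bis(benzyloxy)phenyl]-1-(ethynyloxy)-4-[(triisopropylsilyl)oxy]but-3-yne, via dichlorovinyl ether 15 (not isolated), via lithium alkynyl ether 16 (not isolated)
Conditions: KH, THF, 0 °C; Cl2C=CHCl, 0 °C → rt; then n-BuLi, −78 → −40 °C; H2O, −78 °C
Reagents that add atoms: none
Why: In Greene's one-pot synthesis of terminal ynol ethers the potassium alkoxide adds to dichloroacetylene formed in the flask to give the (E)-1,2-dichlorovinyl ether, and n-BuLi then effects dehydrochlorination and chlorine–lithium exchange to the lithium alkoxyacetylide, which is protonated; the carbinol C–O bond is never broken, so C1 keeps its configuration, and the bulky silyl group should shield the silyloxyalkyne at −78 °C.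

Step 6
Reactants: 18 4-(benzyloxy)-3-methoxybenzaldehyde; 19 diethyl [3-(trimethylsilyl)prop-2-yn-1-yl]phosphonate
Product: 21 1-(benzyloxy)-4-[(1E)-but-1-en-3-yn-1-yl]-2-methoxybenzene, via silylated enyne 20 (not isolated)
Conditions: 19, LiN(SiMe3)2, THF, −78 °C; 18, −78 → 0 °C; then K2CO3 (cat.), MeOH, rt
Reagents that add atoms: none
Why: Horner–Wadsworth–Emmons olefination with a propargylic phosphonate should give the conjugated enyne with the E alkene favoured for an aromatic aldehyde, and K2CO3 in MeOH removes the alkynyl silyl group in the same flask.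

Step 7
Reactants: 17 (1S,2S)-1-[3,4-bis(benzyloxy)phenyl]-2-[3,5-bis(benzyloxy)phenyl]-1-(ethynyloxy)-4-[(triisopropylsilyl)oxy]but-3-yne; 21 1-(benzyloxy)-4-[(1E)-but-1-en-3-yn-1-yl]-2-methoxybenzene
Product: 22 (2S,3S)-2-[3,4-bis(benzyloxy)phenyl]-3-[3,5-bis(benzyloxy)phenyl]-6-{(E)-2-[4-(benzyloxy)-3-methoxyphenyl]ethenyl}-4-[(triisopropylsilyl)oxy]-2,3-dihydro-1-benzofuran
Conditions: Cp*RuCl(cod) (10 mol %), 21 (3 equiv), ClCH2CH2Cl, rt; 17 added slowly by syringe pump
Reagents that add atoms: none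
Why: Proposed new method: oxidative cyclisation of the two tethered alkynes of 17 on the Cp*RuCl fragment should give a bicyclic ruthenacyclopentadiene, and insertion of the alkyne of 21 followed by reductive elimination should release the arene and return the catalyst. The closest known reaction type is the Cp*RuCl(cod)-catalysed (2+2+2) cycloaddition of 1,6-diynes with terminal alkynes, in which a diyne substituted at one terminus gives the meta-substituted arene; a diyne that combines an ynol ether with a silyloxyalkyne has not been used in it. The dihydrofuran ring closes in the oxidative cyclisation, by C3a–C7a bond formation across the three-atom O1–C2–C3 tether, and the benzene ring closes by the intermolecular alkyne insertion and reductive elimination that form C6–C7 and C4–C5. No stereocentre is created, and C2 and C3 lie in the tether, where no bond is broken. The step needs regioselectivity (arylvinyl group on C6 and not on C5), which the size difference between the silyloxy-bearing terminus and the unsubstituted ynol ether terminus should secure, and chemoselectivity for the alkyne over the alkene of 21 and for cross- over self-coupling, which the neutral catalyst, the excess of 21 and the slow addition of 17 at room temperature should secure.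

Step 8
Reactants: 22 (2S,3S)-2-[3,4-bis(benzyloxy)phenyl]-3-[3,5-bis(benzyloxy)phenyl]-6-{(E)-2-[4-(benzyloxy)-3-methoxyphenyl]ethenyl}-4-[(triisopropylsilyl)oxy]-2,3-dihydro-1-benzofuran
Product: 23 (2S,3S)-2-[3,4-bis(benzyloxy)phenyl]-3-[3,5-bis(benzyloxy)phenyl]-6-{(E)-2-[4-(benzyloxy)-3-methoxyphenyl]ethenyl}-2,3-dihydro-1-benzofuran-4-ol
Conditions: Bu4NF, AcOH, THF, 0 °C
Reagents that add atoms: none
Why: Fluoride cleaves the aryl silyl ether (standard desilylation), acetic acid buffers the phenoxide, and the benzyl ethers, the alkene and both stereocentres are inert.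

Step 9
Reactants: 23 (2S,3S)-2-[3,4-bis(benzyloxy)phenyl]-3-[3,5-bis(benzyloxy)phenyl]-6-{(E)-2-[4-(benzyloxy)-3-methoxyphenyl]ethenyl}-2,3-dihydro-1-benzofuran-4-ol
Product: 24 4-[(2S,3S)-3-(3,5-dihydroxyphenyl)-4-hydroxy-6-[(E)-2-(4-hydroxy-3-methoxyphenyl)ethenyl]-2,3-dihydro-1-benzofuran-2-yl]benzene-1,2-diol
Conditions: BCl3, C6HMe5, CH2Cl2, −78 °C; then aqueous work-up
Reagents that add atoms: none
Why: BCl3 with pentamethylbenzene as a non-Lewis-basic benzyl-cation scavenger cleaves aryl benzyl ethers at −78 °C (Lewis-acid debenzylation), conditions under which the aryl methyl ether, the E alkene and the trans-dihydrofuran ring, whose configuration is also the thermodynamically preferred one, are expected to survive.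

Compound list
1 | [3,5-bis(benzyloxy)phenyl]acetic acid | OC(=O)Cc1cc(OCc2ccccc2)cc(OCc2ccccc2)c1 | starting material
2 | (4S)-4-benzyl-1,3-oxazolidin-2-one | O=C1OC[C@H](Cc2ccccc2)N1 | starting material
3 | [3,5-bis(benzyloxy)phenyl]acetic 2,2-dimethylpropanoic anhydride | CC(C)(C)C(=O)OC(=O)Cc1cc(OCc2ccccc2)cc(OCc2ccccc2)c1 | intermediate
4 | (4S)-4-benzyl-3-{[3,5-bis(benzyloxy)phenyl]acetyl}-1,3-oxazolidin-2-one | O=C1OC[C@H](Cc2ccccc2)N1C(=O)Cc1cc(OCc2ccccc2)cc(OCc2ccccc2)c1 | intermediate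
5 | 3,4-bis(benzyloxy)benzaldehyde | O=Cc1ccc(OCc2ccccc2)c(OCc2ccccc2)c1 | starting material
6 | (4S)-4-benzyl-3-{(2R,3S)-3-[3,4-bis(benzyloxy)phenyl]-2-[3,5-bis(benzyloxy)phenyl]-3-[(trimethylsilyl)oxy]propanoyl}-1,3-oxazolidin-2-one | C[Si](C)(C)O[C@H](c1ccc(OCc2ccccc2)c(OCc2ccccc2)c1)[C@H](C(=O)N1[C@@H](Cc2ccccc2)COC1=O)c1cc(OCc2ccccc2)cc(OCc2ccccc2)c1 | intermediate
7 | (4S)-4-benzyl-3-{(2R,3S)-3-[3,4-bis(benzyloxy)phenyl]-2-[3,5-bis(benzyloxy)phenyl]-3-hydroxypropanoyl}-1,3-oxazolidin-2-one | O[C@H](c1ccc(OCc2ccccc2)c(OCc2ccccc2)c1)[C@H](C(=O)N1[C@@H](Cc2ccccc2)COC1=O)c1cc(OCc2ccccc2)cc(OCc2ccccc2)c1 | intermediate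
8 | (2R,3S)-3-[3,4-bis(benzyloxy)phenyl]-2-[3,5-bis(benzyloxy)phenyl]-3-hydroxypropaneperoxoic acid | O[C@H](c1ccc(OCc2ccccc2)c(OCc2ccccc2)c1)[C@H](C(=O)OO)c1cc(OCc2ccccc2)cc(OCc2ccccc2)c1 | intermediate
9 | (2R,3S)-3-[3,4-bis(benzyloxy)phenyl]-2-[3,5-bis(benzyloxy)phenyl]-3-hydroxypropanoic acid | O[C@H](c1ccc(OCc2ccccc2)c(OCc2ccccc2)c1)[C@H](C(=O)O)c1cc(OCc2ccccc2)cc(OCc2ccccc2)c1 | intermediate
10 | methyl (2R,3S)-3-[3,4-bis(benzyloxy)phenyl]-2-[3,5-bis(benzyloxy)phenyl]-3-hydroxypropanoate | O[C@H](c1ccc(OCc2ccccc2)c(OCc2ccccc2)c1)[C@H](C(=O)OC)c1cc(OCc2ccccc2)cc(OCc2ccccc2)c1 | intermediate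
11 | dilithium salt (alkoxide and enolate) of (3R,4S)-4-[3,4-bis(benzyloxy)phenyl]-3-[3,5-bis(benzyloxy)phenyl]-1,1-dibromo-4-hydroxybutan-2-one | [Li+].[Li+].[O-][C@H](c1ccc(OCc2ccccc2)c(OCc2ccccc2)c1)[C@H](C([O-])=C(Br)Br)c1cc(OCc2ccccc2)cc(OCc2ccccc2)c1 | intermediate
12 | dilithium (3S,4S)-4-[3,4-bis(benzyloxy)phenyl]-3-[3,5-bis(benzyloxy)phenyl]-4-oxidobut-1-yn-1-olate | [Li+].[Li+].[O-][C@H](c1ccc(OCc2ccccc2)c(OCc2ccccc2)c1)[C@H](C#C[O-])c1cc(OCc2ccccc2)cc(OCc2ccccc2)c1 | intermediate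
13 | (1S,2S)-1-[3,4-bis(benzyloxy)phenyl]-2-[3,5-bis(benzyloxy)phenyl]-4-[(triisopropylsilyl)oxy]but-3-yn-1-ol | O[C@H](c1ccc(OCc2ccccc2)c(OCc2ccccc2)c1)[C@H](C#CO[Si](C(C)C)(C(C)C)C(C)C)c1cc(OCc2ccccc2)cc(OCc2ccccc2)c1 | intermediate
14 | trichloroethylene | ClC=C(Cl)Cl | starting material
15 | (1S,2S)-1-[3,4-bis(benzyloxy)phenyl]-2-[3,5-bis(benzyloxy)phenyl]-1-{[(E)-1,2-dichloroethenyl]oxy}-4-[(triisopropylsilyl)oxy]but-3-yne | Cl/C=C(/Cl)O[C@H](c1ccc(OCc2ccccc2)c(OCc2ccccc2)c1)[C@H](C#CO[Si](C(C)C)(C(C)C)C(C)C)c1cc(OCc2ccccc2)cc(OCc2ccccc2)c1 | intermediate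
16 | lithium acetylide of 17 (lithium on the terminal carbon of the ynol ether, configuration as in 17) | [Li]C#CO[C@H](c1ccc(OCc2ccccc2)c(OCc2ccccc2)c1)[C@H](C#CO[Si](C(C)C)(C(C)C)C(C)C)c1cc(OCc2ccccc2)cc(OCc2ccccc2)c1 | intermediate
17 | (1S,2S)-1-[3,4-bis(benzyloxy)phenyl]-2-[3,5-bis(benzyloxy)phenyl]-1-(ethynyloxy)-4-[(triisopropylsilyl)oxy]but-3-yne | C#CO[C@H](c1ccc(OCc2ccccc2)c(OCc2ccccc2)c1)[C@H](C#CO[Si](C(C)C)(C(C)C)C(C)C)c1cc(OCc2ccccc2)cc(OCc2ccccc2)c1 | intermediate
18 | 4-(benzyloxy)-3-methoxybenzaldehyde | O=Cc1ccc(OCc2ccccc2)c(OC)c1 | starting material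
19 | diethyl [3-(trimethylsilyl)prop-2-yn-1-yl]phosphonate | CCOP(=O)(CC#C[Si](C)(C)C)OCC | starting material
20 | {(3E)-4-[4-(benzyloxy)-3-methoxyphenyl]but-3-en-1-yn-1-yl}trimethylsilane | C[Si](C)(C)C#C/C=C/c1ccc(OCc2ccccc2)c(OC)c1 | intermediate
21 | 1-(benzyloxy)-4-[(1E)-but-1-en-3-yn-1-yl]-2-methoxybenzene | C#C/C=C/c1ccc(OCc2ccccc2)c(OC)c1 | intermediate
22 | (2S,3S)-2-[3,4-bis(benzyloxy)phenyl]-3-[3,5-bis(benzyloxy)phenyl]-6-{(E)-2-[4-(benzyloxy)-3-methoxyphenyl]ethenyl}-4-[(triisopropylsilyl)oxy]-2,3-dihydro-1-benzofuran | COc1cc(/C=C/c2cc(O[Si](C(C)C)(C(C)C)C(C)C)c3c(c2)O[C@H](c2ccc(OCc4ccccc4)c(OCc4ccccc4)c2)[C@H]3c2cc(OCc4ccccc4)cc(OCc4ccccc4)c2)ccc1OCc1ccccc1 | intermediate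
23 | (2S,3S)-2-[3,4-bis(benzyloxy)phenyl]-3-[3,5-bis(benzyloxy)phenyl]-6-{(E)-2-[4-(benzyloxy)-3-methoxyphenyl]ethenyl}-2,3-dihydro-1-benzofuran-4-ol | COc1cc(/C=C/c2cc(O)c3c(c2)O[C@H](c2ccc(OCc4ccccc4)c(OCc4ccccc4)c2)[C@H]3c2cc(OCc4ccccc4)cc(OCc4ccccc4)c2)ccc1OCc1ccccc1 | intermediate
24 | 4-[(2S,3S)-3-(3,5-dihydroxyphenyl)-4-hydroxy-6-[(E)-2-(4-hydroxy-3-methoxyphenyl)ethenyl]-2,3-dihydro-1-benzofuran-2-yl]benzene-1,2-diol | COc1cc(/C=C/c2cc(O)c3c(c2)O[C@H](c2ccc(O)c(O)c2)[C@H]3c2cc(O)cc(O)c2)ccc1O | target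

Total step count: 9. Longest linear sequence: 8 steps (steps 1 to 5, then 7 to 9); step 6 is the side branch.

Steps most likely to fail

Step 7. The electron-rich diyne may be lost to ruthenium-promoted ionisation or hydration of the benzylic ynol ether or to self-trimerisation before it meets the enyne, or the enyne may insert with the wrong orientation. The fallback uses known chemistry; it sets out from 13 (with 18 for the second component) and returns at 22. The arene is built by a thermal Danheiser benzannulation, which is established for silyloxyalkynes. Alcohol 13 is silylated (Me3SiCl, imidazole, CH2Cl2) to trimethylsilyl ether F1. Aldehyde 18 is converted by Takai iodo-olefination (CrCl2, CHI3, THF) into (E)-alkenyl iodide F2. Iodine–lithium exchange (t-BuLi, −78 °C) and addition to 3-ethoxycyclobut-2-en-1-one give cyclobutenol F3, which on work-up with dilute acid loses ethanol to give 3-alkenylcyclobutenone F4. Heating F1 with F4 in toluene at 80 °C should give phenol F5 by ring opening to the vinylketene, [2+2] addition to the silyloxyalkyne, ring opening and 6π closure. In F5 the hydroxyl sits on the future C7a, the side chain on C3a, the silyloxy group on C4 and the arylvinyl group on C6. Catalytic camphorsulfonic acid (CH2Cl2, 0 °C) then ionises the 3,4-dialkoxybenzylic silyl ether, and the phenol closes the O1–C2 bond trans to the aryl group on C3, which gives 22.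

Step 5. The potassium alkoxide or n-BuLi may take the silyl group off the silyloxyalkyne, the base may epimerise the propargylic benzylic carbon, and the benzylic ynol ether may decay by retro-ene or sigmatropic pathways during isolation. The fallback sets out from 13 and returns at 16; it never generates an alkoxide. Formylation (acetic formic anhydride, pyridine, 0 °C) gives formate F6. Dichloromethylenation of the formyl group (PPh3, CCl4, THF, 60 °C) gives 2,2-dichlorovinyl ether F7. n-BuLi (2.2 equiv, −78 → −40 °C) converts F7 into 16, and water then gives 17.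

Step 4. The lithium aldolate ester may enolise or undergo retro-aldol cleavage before dibromomethyllithium adds, which would erode the configuration, or the alkoxide may be silylated in competition with the ynolate. The fallback sets out from 7 and returns at 11; it also replaces step 3. Transamination with MeNHOMe·HCl and AlMe3 (CH2Cl2, 0 °C) gives Weinreb amide F8, whose aluminium chelate resists retro-aldol cleavage. Addition of dibromomethyllithium (THF, −78 °C) gives a stable chelated adduct and, after acidic work-up, dibromomethyl ketone F9. LiN(SiMe3)2 (2 equiv, −78 °C) converts F9 into 11, from which step 4 continues with n-BuLi and i-Pr3SiCl.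

Further compounds
F1 | step 7 | (1S,2S)-1-[3,4-bis(benzyloxy)phenyl]-2-[3,5-bis(benzyloxy)phenyl]-1-[(trimethylsilyl)oxy]-4-[(triisopropylsilyl)oxy]but-3-yne | C[Si](C)(C)O[C@H](c1ccc(OCc2ccccc2)c(OCc2ccccc2)c1)[C@H](C#CO[Si](C(C)C)(C(C)C)C(C)C)c1cc(OCc2ccccc2)cc(OCc2ccccc2)c1
F2 | step 7 | 1-(benzyloxy)-4-[(E)-2-iodoethenyl]-2-methoxybenzene | I/C=C/c1ccc(OCc2ccccc2)c(OC)c1
F3 | step 7 | 1-{(E)-2-[4-(benzyloxy)-3-methoxyphenyl]ethenyl}-3-ethoxycyclobut-2-en-1-ol | CCOC1=CC(O)(/C=C/c2ccc(OCc3ccccc3)c(OC)c2)C1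
F4 | step 7 | 3-{(E)-2-[4-(benzyloxy)-3-methoxyphenyl]ethenyl}cyclobut-2-en-1-one | O=C1C=C(/C=C/c2ccc(OCc3ccccc3)c(OC)c2)C1
F5 | step 7 | 2-{(1S,2S)-2-[3,4-bis(benzyloxy)phenyl]-1-[3,5-bis(benzyloxy)phenyl]-2-[(trimethylsilyl)oxy]ethyl}-5-{(E)-2-[4-(benzyloxy)-3-methoxyphenyl]ethenyl}-3-[(triisopropylsilyl)oxy]phenol | C[Si](C)(C)O[C@H](c1ccc(OCc2ccccc2)c(OCc2ccccc2)c1)[C@H](c1c(O)cc(/C=C/c2ccc(OCc3ccccc3)c(OC)c2)cc1O[Si](C(C)C)(C(C)C)C(C)C)c1cc(OCc2ccccc2)cc(OCc2ccccc2)c1
F6 | step 5 | (1S,2S)-1-[3,4-bis(benzyloxy)phenyl]-2-[3,5-bis(benzyloxy)phenyl]-4-[(triisopropylsilyl)oxy]but-3-yn-1-yl formate | O=CO[C@H](c1ccc(OCc2ccccc2)c(OCc2ccccc2)c1)[C@H](C#CO[Si](C(C)C)(C(C)C)C(C)C)c1cc(OCc2ccccc2)cc(OCc2ccccc2)c1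
F7 | step 5 | (1S,2S)-1-[3,4-bis(benzyloxy)phenyl]-2-[3,5-bis(benzyloxy)phenyl]-1-[(2,2-dichloroethenyl)oxy]-4-[(triisopropylsilyl)oxy]but-3-yne | ClC(Cl)=CO[C@H](c1ccc(OCc2ccccc2)c(OCc2ccccc2)c1)[C@H](C#CO[Si](C(C)C)(C(C)C)C(C)C)c1cc(OCc2ccccc2)cc(OCc2ccccc2)c1
F8 | step 4 | (2R,3S)-3-[3,4-bis(benzyloxy)phenyl]-2-[3,5-bis(benzyloxy)phenyl]-3-hydroxy-N-methoxy-N-methylpropanamide | O[C@H](c1ccc(OCc2ccccc2)c(OCc2ccccc2)c1)[C@H](C(=O)N(C)OC)c1cc(OCc2ccccc2)cc(OCc2ccccc2)c1
F9 | step 4 | (3R,4S)-4-[3,4-bis(benzyloxy)phenyl]-3-[3,5-bis(benzyloxy)phenyl]-1,1-dibromo-4-hydroxybutan-2-one | O[C@H](c1ccc(OCc2ccccc2)c(OCc2ccccc2)c1)[C@H](C(=O)C(Br)Br)c1cc(OCc2ccccc2)cc(OCc2ccccc2)c1
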